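The data were generated by integration from invented constants; noise was put on by code.

The amounts of L and Z in the autumn flask add up to 100% at 4.00 min, so L comes from Z. From then to 20.0 min L falls from 14.9% to 5.0% while Z rises from 85.1% to 95.2%, so L goes back to Z. For the next run of this flask the charges stay as they are, and the decision is when to draw it.

| flask | Z | X | J | remark | time |
|---|---|---|---|---|---|
| autumn | 1 M | 1 M | 2 M | the very flask that is asked about, followed so far |  |
| spring | 1 M | 2 M | 2 M | run made earlier |  |
| flask | 1.0 M | 1.00 M | 2.00 M |  | 1.0 h |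

| run | time / min | L / % | Z / % |
|---|---|---|---|
| autumn | 0.833 | 9.8 | 90.4 |
| autumn | 1.33 | 12.4 | 87.7 |
| autumn | 2.00 | 14.8 | 85.3 |
| autumn | 4.00 | 14.9 | 85.1 |
| autumn | 6.00 | 12.9 | 87.1 |
| autumn | 10.0 | 9.2 | 91.2 |
| autumn | 20.0 | 5.0 | 95.2 |
| spring | 0.833 | 18.1 | 81.4 |
| spring | 1.50 | 24.3 | 75.1 |
| spring | 3.00 | 29.4 | 70.6 |
| spring | 6.00 | 26.7 | 72.8 |
| spring | 15.0 | 18.7 | 81.6 |
| spring | 30.0 | 15.5 | 84.7 |
| spring | 60.0 | 13.9 | 85.0 |

(readings scatter by 0.3 percentage points)

- time up to 1.0 h at which L stands highest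
- the amount of L, in percent of the Z charged, at that time

Doubling X to 2 M in the spring run took L over Z at 0.833 min from 0.108 to 0.222, twice, so X feeds L. If L forms from Z and X and returns, then where L stands still the way in equals the way back, a quasi-equilibrium, and L over Z is proportional to the free X. The reckoning here reads that ratio at 4.00 min, the highest autumn reading of L:

L / Z = 14.9% / 85.1% = 0.175

This is the holding ratio, L over Z while L stands still.

The autumn readings at 2.00 min and 4.00 min differ by less than their scatter of 0.3 percentage points, so the turn lies near their midpoint: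

(2.00 min + 4.00 min) / 2 = 3.00 min

By 20.0 min the ratio has sunk to 0.0525, so the draw belongs at the turn.

The forecast puts the peak at 0.048 h with 15.5%: “The maximum is therefore the early one.”

The flask gives 15.3% at 0.0512 h.

    J + X ⇌ E (K = 15.0 L mol⁻¹, k = 0.220 L mol⁻¹ min⁻¹)
    Z + X ⇌ L (K = 0.660 L mol⁻¹, k = 0.170 L mol⁻¹ min⁻¹)
    X → D (k = 9.00 × 10⁻⁵ min⁻¹)

Z + X and L relax with a half-life of 1.61 min at 1.00 h, shorter than the 1.0 h allowed, and 0.175 over the 27.3% of X standing at 0.0512 h makes 0.641 per whole charge of X, so the 5.55% of X left in the flask at 1.00 h gives 0.0356, where the flask holds 0.0367. In the neighbour flask with 0.50 M of J, the 37.5% of X left at 1.00 h gives 0.240, and that flask holds 0.248.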